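**Retrosynthetic overview**
- Last bond: the ester C–O, made by Mitsunobu coupling of a primary alcohol (benzylic OH masked as a triethylsilyl ether) with O-TBS-protected (Z)-2-(hydroxymethyl)but-2-enoic acid; one global desilylation ends the route.
- Alcohol fragment: reduction of an anti α-cinnamyl β-silyloxy ester, whose C2–CH2 bond comes from a new palladium-catalysed cinnamylation of the chelated dianion of an (S)-β-hydroxy ester (anti 1,2-induction sets C2).
- The (S)-carbinol comes from asymmetric transfer hydrogenation of ethyl 3-(4-methoxyphenyl)-3-oxopropanoate; the cinnamyl carbonate comes from methyl 3,4-dimethoxycinnamate.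
- Acid fragment: trans-hydrostannation of but-2-yn-1-ol, then methoxycarbonylation, fixes the Z (methyl cis to carbonyl) geometry.
- No ring is formed; both benzene rings are bought intact.

Assumption: the SMILES is read as (1S,2S) at the diol core (benzylic carbinol S, branching carbon S, i.e. the anti-aldol-type relationship), E at the styrene and Z at the enoate; all numbered starting materials are catalogue compounds.

**Route**

Step 1
Reactants: 1 ethyl 3-(4-methoxyphenyl)-3-oxopropanoate
Product: 2 ethyl (3S)-3-hydroxy-3-(4-methoxyphenyl)propanoate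
Conditions: RuCl[(S,S)-TsDPEN](p-cymene) (1 mol %), HCO2H/Et3N (5:2), 40 °C
Reagents that add atoms: none
Why: Noyori-type asymmetric transfer hydrogenation of an aryl ketone, in which the (S,S)-TsDPEN ruthenium hydride delivers H to the face that gives the (S)-benzylic alcohol (same sense as for acetophenone), setting the carbinol stereocentre of the target while the ester is untouched.

Step 2
Reactants: 3 methyl (2E)-3-(3,4-dimethoxyphenyl)prop-2-enoate
Product: 4 (2E)-3-(3,4-dimethoxyphenyl)prop-2-en-1-ol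
Conditions: i-Bu2AlH (2.3 equiv), CH2Cl2, −78 °C; aq. KNaC4H4O6 (potassium sodium tartrate)
Reagents that add atoms: none
Why: 1,2-reduction of the enoate by the aluminium hydride at −78 °C gives the allylic alcohol and leaves the E-alkene and aryl ethers alone.

Step 3
Reactants: 4 (2E)-3-(3,4-dimethoxyphenyl)prop-2-en-1-ol
Product: 5 (2E)-3-(3,4-dimethoxyphenyl)prop-2-en-1-yl ethyl carbonate
Conditions: ClCO2Et, pyridine, CH2Cl2, 0 °C
Reagents that add atoms: ethyl chloroformate, CCOC(=O)Cl
Why: O-acylation with a chloroformate gives a bench-stable allylic carbonate, and its ethyl group matches the ethyl ester of 2 so that the ethoxide released in step 4 cannot scramble that ester.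

Step 4
Reactants: 2 ethyl (3S)-3-hydroxy-3-(4-methoxyphenyl)propanoate; 5 (2E)-3-(3,4-dimethoxyphenyl)prop-2-en-1-yl ethyl carbonate
Product: 7 ethyl (2R,3S)-2-[(2E)-3-(3,4-dimethoxyphenyl)prop-2-en-1-yl]-3-hydroxy-3-(4-methoxyphenyl)propanoate, via dilithium alkoxide-enolate 6 (not isolated)
Conditions: LiN(i-Pr)2 (2.1 equiv), THF, −78 to −30 °C; then 5 (1.1 equiv), [Pd(C3H5)Cl]2 (1 mol %), PPh3 (4.5 mol %), −78 to −30 °C; AcOH quench
Reagents that add atoms: lithium diisopropylamide, CC(C)[N-]C(C)C.[Li+] (its lithium is in 6 only; nothing from it stays in 7)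
Why: Proposed new method: palladium-catalysed allylic alkylation with a chelated β-hydroxy ester dianion as nucleophile — zerovalent palladium ionises carbonate 5 at −78 °C to a cationic (1-aryl-η3-allyl)Pd(PPh3)2 complex (ethyl carbonate leaves and falls apart to CO2 and ethoxide), the lithium-chelated enolate carbon of 6 attacks the unsubstituted CH2 terminus from the face opposite palladium so the cinnamyl unit arrives linear and E, and the six-membered Li–O–C=C–C–O chelate lets the electrophile approach only anti to the aryl group on the carbinol carbon, which sets C2 as R (anti, 2R,3S) at a temperature where the electron-rich aldolate does not undergo retro-aldol and without the unstable electron-rich cinnamyl bromide; the closest known reaction types are the Fráter–Seebach alkylation of β-hydroxy ester dianions with allyl halides (same anti 1,2-induction) and the Tsuji–Trost allylation of metal-chelated amino-ester enolates with allyl carbonates at −78 °C.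

Step 5
Reactants: 7 ethyl (2R,3S)-2-[(2E)-3-(3,4-dimethoxyphenyl)prop-2-en-1-yl]-3-hydroxy-3-(4-methoxyphenyl)propanoate
Product: 8 ethyl (2R,3S)-2-[(2E)-3-(3,4-dimethoxyphenyl)prop-2-en-1-yl]-3-(4-methoxyphenyl)-3-[(triethylsilyl)oxy]propanoate
Conditions: Et3SiOTf, 2,6-lutidine, CH2Cl2, −78 °C
Reagents that add atoms: triethylsilyl trifluoromethanesulfonate, CC[Si](CC)(CC)OS(=O)(=O)C(F)(F)F
Why: Silyl triflate/2,6-lutidine silylation of the hindered benzylic alcohol is fast at −78 °C and neither epimerises C2 nor provokes retro-aldol.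

Step 6
Reactants: 8 ethyl (2R,3S)-2-[(2E)-3-(3,4-dimethoxyphenyl)prop-2-en-1-yl]-3-(4-methoxyphenyl)-3-[(triethylsilyl)oxy]propanoate
Product: 9 (2S,4E)-5-(3,4-dimethoxyphenyl)-2-{(S)-(4-methoxyphenyl)[(triethylsilyl)oxy]methyl}pent-4-en-1-ol
Conditions: i-Bu2AlH (2.5 equiv), CH2Cl2, −78 °C; aq. KNaC4H4O6
Reagents that add atoms: none
Why: Hydride reduction of the ester to the primary alcohol at low temperature leaves the secondary silyl ether, the styrene and both stereocentres untouched (the label of C2 changes from R to S only because the substituent priorities change).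

Step 7
Reactants: 10 but-2-yn-1-ol
Product: 11 (2Z)-2-(tributylstannyl)but-2-en-1-ol
Conditions: Bu3SnH (1.1 equiv), [Cp*RuCl]4 (1.25 mol %), CH2Cl2, rt
Reagents that add atoms: tributylstannane, CCCC[SnH](CCCC)CCCC
Why: Hydroxyl-directed ruthenium-catalysed trans-hydrostannation adds H and Sn anti across the alkyne with tin on the carbon next to CH2OH, which fixes the geometry (methyl cis to tin) that becomes the Z-enoate.

Step 8
Reactants: 11 (2Z)-2-(tributylstannyl)but-2-en-1-ol
Product: 12 methyl (2Z)-2-(hydroxymethyl)but-2-enoate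
Conditions: Pd(OAc)2 (5 mol %), Ph3As (10 mol %), 1,4-benzoquinone (1.5 equiv), CF3CO2H (0.3 equiv), CO (1 atm), MeOH, rt
Reagents that add atoms: carbon monoxide, [C-]#[O+]; methanol, CO
Why: Oxidative methoxycarbonylation of the alkenylstannane (tin-to-palladium transmetalation on divalent palladium, CO insertion, methanolysis, benzoquinone reoxidising zerovalent palladium) replaces tin by CO2Me with retention of alkene geometry.

Step 9
Reactants: 12 methyl (2Z)-2-(hydroxymethyl)but-2-enoate
Product: 13 methyl (2Z)-2-({[tert-butyl(dimethyl)silyl]oxy}methyl)but-2-enoate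
Conditions: TBSCl, imidazole, DMF, 0 °C to rt
Reagents that add atoms: tert-butyldimethylsilyl chloride, CC(C)(C)[Si](C)(C)Cl
Why: Standard imidazole-promoted silylation of the primary allylic alcohol.

Step 10
Reactants: 13 methyl (2Z)-2-({[tert-butyl(dimethyl)silyl]oxy}methyl)but-2-enoate
Product: 14 (2Z)-2-({[tert-butyl(dimethyl)silyl]oxy}methyl)but-2-enoic acid
Conditions: LiOH·H2O (3 equiv), THF/MeOH/H2O, 0 °C to rt; then 1 M HCl to pH 4
Reagents that add atoms: lithium hydroxide, [Li+].[OH-]
Why: Saponification (acyl substitution by hydroxide) at or below room temperature cleaves the methyl ester without Z-to-E isomerisation, and the primary TBS ether survives LiOH.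

Step 11
Reactants: 9 (2S,4E)-5-(3,4-dimethoxyphenyl)-2-{(S)-(4-methoxyphenyl)[(triethylsilyl)oxy]methyl}pent-4-en-1-ol; 14 (2Z)-2-({[tert-butyl(dimethyl)silyl]oxy}methyl)but-2-enoic acid
Product: 16 (2S,4E)-5-(3,4-dimethoxyphenyl)-2-{(S)-(4-methoxyphenyl)[(triethylsilyl)oxy]methyl}pent-4-en-1-yl (2Z)-2-({[tert-butyl(dimethyl)silyl]oxy}methyl)but-2-enoate, via alkoxyphosphonium carboxylate 15 (not isolated)
Conditions: PPh3 (1.5 equiv), diisopropyl azodicarboxylate (1.5 equiv), THF, 0 °C to rt
Reagents that add atoms: triphenylphosphine, c1ccc(cc1)P(c1ccccc1)c1ccccc1 (in 15 only; nothing from it stays in 16)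
Why: Mitsunobu esterification activates the primary alcohol as its alkoxyphosphonium ion and the carboxylate displaces it at CH2 (SN2), so the acid is never activated (no Z/E leakage) and no stereocentre is touched.

Step 12
Reactants: 16 (2S,4E)-5-(3,4-dimethoxyphenyl)-2-{(S)-(4-methoxyphenyl)[(triethylsilyl)oxy]methyl}pent-4-en-1-yl (2Z)-2-({[tert-butyl(dimethyl)silyl]oxy}methyl)but-2-enoate
Product: 17 (2S,4E)-5-(3,4-dimethoxyphenyl)-2-[(S)-hydroxy(4-methoxyphenyl)methyl]pent-4-en-1-yl (2Z)-2-(hydroxymethyl)but-2-enoate (CNP0210582.1)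
Conditions: HF·pyridine, pyridine, THF, 0 °C; aq. NaHCO3
Reagents that add atoms: none
Why: Fluoride-driven desilylation (strong Si–F bond) removes the secondary triethylsilyl and the primary TBS ether in one operation under buffered, weakly acidic conditions that neither ionise the 4-methoxybenzylic alcohol nor promote 1,3-acyl migration.

**Compound list**

1 | ethyl 3-(4-methoxyphenyl)-3-oxopropanoate | CCOC(=O)CC(=O)c1ccc(OC)cc1 | starting material
2 | ethyl (3S)-3-hydroxy-3-(4-methoxyphenyl)propanoate | CCOC(=O)C[C@H](O)c1ccc(OC)cc1 | intermediate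
3 | methyl (2E)-3-(3,4-dimethoxyphenyl)prop-2-enoate | COC(=O)/C=C/c1ccc(OC)c(OC)c1 | starting material
4 | (2E)-3-(3,4-dimethoxyphenyl)prop-2-en-1-ol | OC/C=C/c1ccc(OC)c(OC)c1 | intermediate
5 | (2E)-3-(3,4-dimethoxyphenyl)prop-2-en-1-yl ethyl carbonate | CCOC(=O)OC/C=C/c1ccc(OC)c(OC)c1 | intermediate
6 | dilithium (1E,3S)-1-ethoxy-3-(4-methoxyphenyl)prop-1-ene-1,3-bis(olate), lithium-chelated, enolate oxygen cis to the carbinol carbon (not isolated) | CCO/C([O-])=C/[C@H]([O-])c1ccc(OC)cc1.[Li+].[Li+] | intermediate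
7 | ethyl (2R,3S)-2-[(2E)-3-(3,4-dimethoxyphenyl)prop-2-en-1-yl]-3-hydroxy-3-(4-methoxyphenyl)propanoate | CCOC(=O)[C@H](C/C=C/c1ccc(OC)c(OC)c1)[C@H](O)c1ccc(OC)cc1 | intermediate
8 | ethyl (2R,3S)-2-[(2E)-3-(3,4-dimethoxyphenyl)prop-2-en-1-yl]-3-(4-methoxyphenyl)-3-[(triethylsilyl)oxy]propanoate | CCOC(=O)[C@H](C/C=C/c1ccc(OC)c(OC)c1)[C@H](O[Si](CC)(CC)CC)c1ccc(OC)cc1 | intermediate
9 | (2S,4E)-5-(3,4-dimethoxyphenyl)-2-{(S)-(4-methoxyphenyl)[(triethylsilyl)oxy]methyl}pent-4-en-1-ol | OC[C@H](C/C=C/c1ccc(OC)c(OC)c1)[C@H](O[Si](CC)(CC)CC)c1ccc(OC)cc1 | intermediate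
10 | but-2-yn-1-ol | CC#CCO | starting material
11 | (2Z)-2-(tributylstannyl)but-2-en-1-ol | C/C=C(/CO)[Sn](CCCC)(CCCC)CCCC | intermediate
12 | methyl (2Z)-2-(hydroxymethyl)but-2-enoate | C/C=C(/CO)C(=O)OC | intermediate
13 | methyl (2Z)-2-({[tert-butyl(dimethyl)silyl]oxy}methyl)but-2-enoate | C/C=C(/CO[Si](C)(C)C(C)(C)C)C(=O)OC | intermediate
14 | (2Z)-2-({[tert-butyl(dimethyl)silyl]oxy}methyl)but-2-enoic acid | C/C=C(/CO[Si](C)(C)C(C)(C)C)C(=O)O | intermediate
15 | {[(2S,4E)-5-(3,4-dimethoxyphenyl)-2-{(S)-(4-methoxyphenyl)[(triethylsilyl)oxy]methyl}pent-4-en-1-yl]oxy}triphenylphosphonium (2Z)-2-({[tert-butyl(dimethyl)silyl]oxy}methyl)but-2-enoate (not isolated) | C/C=C(/CO[Si](C)(C)C(C)(C)C)C(=O)[O-].c1ccccc1[P+](c1ccccc1)(c1ccccc1)OC[C@H](C/C=C/c1ccc(OC)c(OC)c1)[C@H](O[Si](CC)(CC)CC)c1ccc(OC)cc1 | intermediate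
16 | (2S,4E)-5-(3,4-dimethoxyphenyl)-2-{(S)-(4-methoxyphenyl)[(triethylsilyl)oxy]methyl}pent-4-en-1-yl (2Z)-2-({[tert-butyl(dimethyl)silyl]oxy}methyl)but-2-enoate | C/C=C(/CO[Si](C)(C)C(C)(C)C)C(=O)OC[C@H](C/C=C/c1ccc(OC)c(OC)c1)[C@H](O[Si](CC)(CC)CC)c1ccc(OC)cc1 | intermediate
17 | (2S,4E)-5-(3,4-dimethoxyphenyl)-2-[(S)-hydroxy(4-methoxyphenyl)methyl]pent-4-en-1-yl (2Z)-2-(hydroxymethyl)but-2-enoate | C/C=C(/CO)C(=O)OC[C@H](C/C=C/c1ccc(OC)c(OC)c1)[C@H](O)c1ccc(OC)cc1 | target

**Step count and risks**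

Total steps: 12. Longest linear sequence: 7 (steps 2, 3, 4, 5, 6, 11, 12).

The three steps most likely to fail:

Step 4 (the proposed new step). Risks are acyl transfer from the carbonate to the dianion, O-allylation, or weaker anti induction with the bulky π-allyl electrophile than with simple halides. Fallback with known chemistry, setting out from 2 and coming back at 9: the same dianion 6 is alkylated in the classical Fráter–Seebach way with allyl bromide (LiN(i-Pr)2 2.1 equiv, THF/DMPU, −78 to −20 °C; anti) to give ethyl (2R)-2-[(S)-hydroxy(4-methoxyphenyl)methyl]pent-4-enoate F1. Et3SiOTf/2,6-lutidine then gives ethyl (2R)-2-{(S)-(4-methoxyphenyl)[(triethylsilyl)oxy]methyl}pent-4-enoate F2, and i-Bu2AlH (CH2Cl2, −78 °C) gives (2S)-2-{(S)-(4-methoxyphenyl)[(triethylsilyl)oxy]methyl}pent-4-en-1-ol F3. Cross-metathesis of F3 with 3,4-dimethoxystyrene (3 equiv, second-generation Grubbs catalyst 5 mol %, CH2Cl2, 40 °C) installs the E-styrene and returns to the route at 9.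

Step 10. Hydrolysis of the hindered Z-enoate may be slow, and forcing it risks Z-to-E isomerisation or loss of the silyl group. Fallback, setting out from 11 and coming back at 16: I2 (CH2Cl2, 0 °C) converts 11 with retention into (2Z)-2-iodobut-2-en-1-ol F4, and TBSCl/imidazole gives tert-butyl{[(2Z)-2-iodobut-2-en-1-yl]oxy}dimethylsilane F5. Palladium-catalysed alkoxycarbonylation of F5 (1.5 equiv) with alcohol 9 (PdCl2(PPh3)2 5 mol %, CO 1 atm, Et3N, DMF, 60 °C) gives 16 directly, so neither the free acid nor step 11 is needed.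

Step 11. The SN2 displacement at the β-branched CH2 next to a bulky silyloxybenzyl group may be sluggish. Fallback, setting out from 14 (with 9) and coming back at 16: 14 is converted with 2,4,6-trichlorobenzoyl chloride and Et3N (toluene, rt) into (2Z)-2-({[tert-butyl(dimethyl)silyl]oxy}methyl)but-2-enoic 2,4,6-trichlorobenzoic anhydride F6. Alcohol 9 is then acylated with it (DMAP 0.2 equiv, toluene, rt; Yamaguchi esterification), which moves bond formation from the hindered carbon to oxygen.

Further compounds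
F1 | step 4 | ethyl (2R)-2-[(S)-hydroxy(4-methoxyphenyl)methyl]pent-4-enoate | CCOC(=O)[C@H](CC=C)[C@H](O)c1ccc(OC)cc1
F2 | step 4 | ethyl (2R)-2-{(S)-(4-methoxyphenyl)[(triethylsilyl)oxy]methyl}pent-4-enoate | CCOC(=O)[C@H](CC=C)[C@H](O[Si](CC)(CC)CC)c1ccc(OC)cc1
F3 | step 4 | (2S)-2-{(S)-(4-methoxyphenyl)[(triethylsilyl)oxy]methyl}pent-4-en-1-ol | OC[C@H](CC=C)[C@H](O[Si](CC)(CC)CC)c1ccc(OC)cc1
F4 | step 10 | (2Z)-2-iodobut-2-en-1-ol | C/C=C(/CO)I
F5 | step 10 | tert-butyl{[(2Z)-2-iodobut-2-en-1-yl]oxy}dimethylsilane | C/C=C(/CO[Si](C)(C)C(C)(C)C)I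
F6 | step 11 | (2Z)-2-({[tert-butyl(dimethyl)silyl]oxy}methyl)but-2-enoic 2,4,6-trichlorobenzoic anhydride | C/C=C(/CO[Si](C)(C)C(C)(C)C)C(=O)OC(=O)c1c(Cl)cc(Cl)cc1Cl
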